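**Retrosynthetic overview**

1. Target 31 ⇒ tri-O-benzyl ether 30 (BCl3) ⇒ ring D (pyranone of the aromatic chromone) by 6-endo closure of phenol 28 onto a ketal-masked ynone ⇒ ring C (its benzene ring) by Dötz benzannulation of chromium carbene 26 with diyne ketal 19.
2. Feature: in ring C (C4a'–C5'–C6'–C7'–C8'–C8a') the ether carbon C6' lies para to C8a'–O1' and ortho to C7'–OMe, a 4-alkoxyphenol with a neighbouring methoxyl. The carbene carbon becomes C6', the 1-methoxyvinyl carbons C7' and C8', one CO ligand C8a', the alkyne C5' and C4a', so the C8–O bond exists before the arene and is never broken.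
3. 26 ⇒ 8-hydroxy-5,6,7-tri-O-benzyl tetrahydrochromone 15 + acylchromate 24 (acyloxycarbene alcoholysis). The alkyne already carries C4', C3', C2' and the phenethyl chain, because a Claisen condensation after the benzannulation would put strong base on a pyranone with an acidic C8–H next to the C7 benzyloxy group.
4. 15 ⇒ ring B (first pyranone) by aldol addition of cyclohexanone 9 to 5-phenylpent-2-ynal, oxidation and 6-endo cyclisation. 9 ⇒ alkenyl bromide 7 ⇒ (1S,2S)-3-bromocyclohexa-3,5-diene-1,2-diol 1, whose cis-diol is C7/C8; anti epoxidation and allylic trans opening set C6 and C5.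
5. Ring order: A (carbocycle C4a–C8a, from 1) → B (step 11) → C (step 18) → D (step 19).

Key step: step 18

Remark: diol 1 (whole-cell dioxygenation product of bromobenzene) is taken as a catalogue compound; unprimed locants are those of the tetrahydrochromone of the target, primed locants those of the aromatic chromone, also for carbocyclic intermediates.

**Route**

Step 1
Reactants: 1 (1S,2S)-3-bromocyclohexa-3,5-diene-1,2-diol
Product: 2 (3aS,7aS)-4-bromo-2-(4-methoxyphenyl)-3a,7a-dihydro-1,3-benzodioxole (either configuration at the acetal carbon)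
Conditions: 4-MeOC6H4CH(OMe)2, CSA (cat.), CH2Cl2, −20 °C; Et3N
Reagents that add atoms: 4-methoxybenzaldehyde dimethyl acetal, COC(OC)c1ccc(OC)cc1
Why: Acid-catalysed transacetalisation of the cis-diol at low temperature outruns dehydration to bromophenol and leaves C7 and C8 untouched; 2 is used at once because such dienes dimerise.

Step 2
Reactants: 2 acetal from step 1
Product: 3 (1S,2S)-3-bromo-2-[(4-methoxybenzyl)oxy]cyclohexa-3,5-dien-1-ol
Conditions: i-Bu2AlH, CH2Cl2, −78 → 0 °C
Reagents that add atoms: none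
Why: Reductive acetal cleavage in which aluminium binds the more basic, less hindered oxygen remote from the bromoalkene, that C–O bond ionises and hydride reduces the oxocarbenium ion, so the PMB ether should end on O8 and O7 is freed.

Step 3
Reactants: 3 mono-PMB dienol
Product: 4 (5S,6S)-5-(benzyloxy)-1-bromo-6-[(4-methoxybenzyl)oxy]cyclohexa-1,3-diene
Conditions: NaH, BnBr, Bu4NI (cat.), THF, 0 °C
Reagents that add atoms: benzyl bromide, BrCc1ccccc1
Why: Williamson etherification of the alkoxide at 0 °C is faster than base-induced aromatisation and gives O7 its permanent benzyl group.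

Step 4
Reactants: 4 diene diether
Product: 5 (1R,4S,5S,6R)-5-(benzyloxy)-3-bromo-4-[(4-methoxybenzyl)oxy]-7-oxabicyclo[4.1.0]hept-2-ene
Conditions: mCPBA, NaHCO3, CH2Cl2, 0 °C
Reagents that add atoms: 3-chloroperoxybenzoic acid, OOC(=O)c1cccc(Cl)c1
Why: Prilezhaev epoxidation takes the electron-richer alkene without bromine on the face opposite to the two cis ether groups, which places the epoxide oxygen (later O6) trans to O7.

Step 5
Reactants: 5 vinyl epoxide
Product: 6 (1R,2S,5S,6S)-6-(benzyloxy)-4-bromo-5-[(4-methoxybenzyl)oxy]cyclohex-3-ene-1,2-diol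
Conditions: KOH, H2O/DMSO, 80 °C
Reagents that add atoms: water, O
Why: SN2 opening of the vinyl epoxide by hydroxide at the allylic carbon (activated by the alkene, while C6 is screened by the C7 benzyloxy group) inverts C5 and gives the 5,6-trans diol.

Step 6
Reactants: 6 trans-diol
Product: 7 (3S,4R,5S,6S)-3,4,5-tris(benzyloxy)-1-bromo-6-[(4-methoxybenzyl)oxy]cyclohex-1-ene
Conditions: NaH, BnBr, Bu4NI (cat.), DMF, 0 °C → rt
Reagents that add atoms: benzyl bromide, BrCc1ccccc1
Why: Double Williamson etherification; the alkenyl bromide and the four stereocentres are inert to the base.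

Step 7
Reactants: 7 alkenyl bromide
Product: 9 (2S,3S,4R,5S)-3,4,5-tris(benzyloxy)-2-[(4-methoxybenzyl)oxy]cyclohexan-1-one, via alkenyl pinacol boronate 8 (not isolated)
Conditions: B2pin2, PdCl2(dppf) (cat.), KOAc, 1,4-dioxane, 80 °C; then NaBO3·4H2O, THF/H2O, rt
Reagents that add atoms: sodium perborate, [Na+].[O-]OB=O
Why: Miyaura borylation (oxidative addition of zerovalent palladium into C–Br, transmetalation, reductive elimination) and oxidation of the alkenyl C–B bond give the enol at the former C–Br carbon, which tautomerises to the C8a ketone; near-neutral perborate is chosen so that the axial C8 alkoxy centre does not epimerise and the β-benzyloxy group is not eliminated.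

Step 8
Reactants: 10 4-phenyl-1-butyne
Product: 11 5-phenylpent-2-ynal
Conditions: n-BuLi, THF, −78 °C; DMF; aq. KH2PO4 (inverse quench)
Reagents that add atoms: N,N-dimethylformamide, CN(C)C=O
Why: Formylation of the lithium acetylide with DMF; the buffered inverse quench frees the ynal without adding dimethylamine back to it.

Step 9
Reactants: 9 cyclohexanone; 11 5-phenylpent-2-ynal
Product: 12 (2S,3S,4R,5S)-3,4,5-tris(benzyloxy)-6-(1-hydroxy-5-phenylpent-2-yn-1-yl)-2-[(4-methoxybenzyl)oxy]cyclohexan-1-one (diastereomers at C6 and at the carbinol)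
Conditions: LiN(i-Pr)2, THF, −78 °C; then 11; AcOH, −78 °C
Reagents that add atoms: none
Why: Directed aldol addition: the amide base removes a proton of the unhindered CH2 rather than the methine bearing OPMB, and at −78 °C the enolate adds to the ynal before benzyl alkoxide can be lost; the two new centres are erased in steps 10 and 11.

Step 10
Reactants: 12 aldol adduct
Product: 13 (2S,3S,4R,5S)-3,4,5-tris(benzyloxy)-2-[(4-methoxybenzyl)oxy]-6-(5-phenylpent-2-ynoyl)cyclohexan-1-one (largely the chelated enol)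
Conditions: Dess–Martin periodinane, NaHCO3, CH2Cl2, 0 °C → rt
Reagents that add atoms: none
Why: Dess–Martin oxidation of the propargylic carbinol under buffered, non-basic conditions gives the 2-alkynoyl ketone without touching the PMB ether or the β-benzyloxy group.

Step 11
Reactants: 13 ynedione
Product: 14 (5S,6R,7S,8S)-5,6,7-tris(benzyloxy)-8-[(4-methoxybenzyl)oxy]-2-(2-phenylethyl)-5,6,7,8-tetrahydro-4H-chromen-4-one
Conditions: Ph3PAuNTf2 (5 mol %), CH2Cl2, rt
Reagents that add atoms: none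
Why: Gold-catalysed 6-endo-dig cycloisomerisation in which the enol oxygen at C8a adds to the β-carbon of the gold-activated ynone and protodeauration gives the 4-pyranone (ring B) under neutral conditions.

Step 12
Reactants: 14 PMB ether
Product: 15 (5S,6R,7R,8S)-5,6,7-tris(benzyloxy)-8-hydroxy-2-(2-phenylethyl)-5,6,7,8-tetrahydro-4H-chromen-4-one (C7 descriptor changes by priority only)
Conditions: DDQ, CH2Cl2/pH 7 buffer, 0 °C → rt
Reagents that add atoms: none
Why: Oxidative PMB removal: DDQ abstracts hydride from the electron-rich benzylic CH2 and water collapses the oxocarbenium ion to anisaldehyde and the C8 alcohol, while the plain benzyl ethers react much more slowly.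

Step 13
Reactants: 11 5-phenylpent-2-ynal; 16 ethynylmagnesium bromide (HC≡CMgBr)
Product: 17 7-phenylhepta-1,4-diyn-3-ol (racemic)
Conditions: THF, −78 → 0 °C; aq. NH4Cl
Reagents that add atoms: none
Why: 1,2-Addition of the alkynyl Grignard reagent to the ynal; the carbinol centre is removed in step 14.

Step 14
Reactants: 17 diynol
Product: 18 7-phenylhepta-1,4-diyn-3-one
Conditions: MnO2, CH2Cl2, rt
Reagents that add atoms: none
Why: MnO2 oxidises the doubly propargylic alcohol under neutral conditions to the cross-conjugated diynone, which is used cold and without storage.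

Step 15
Reactants: 18 diynone
Product: 19 2-ethynyl-2-(4-phenylbut-1-yn-1-yl)-1,3-dioxolane
Conditions: Me3SiOCH2CH2OSiMe3, Me3SiOTf (cat.), CH2Cl2, −78 → −20 °C; pyridine
Reagents that add atoms: 1,2-bis(trimethylsilyloxy)ethane, C[Si](C)(C)OCCO[Si](C)(C)C
Why: Aprotic silyl-transfer ketalisation avoids conjugate addition of free glycol to the diynone and turns the ynone into a sterically biased, electronically ordinary terminal alkyne.

Step 16
Reactants: 20 methyl vinyl ether; 21 Cr(CO)6
Product: 24 tetramethylammonium pentacarbonyl(2-methoxy-1-oxidoprop-2-en-1-ylidene)chromate, via 1-methoxyvinyllithium 22 (not isolated), via lithium acylchromate 23 (not isolated)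
Conditions: t-BuLi, THF, −78 → 0 °C; Cr(CO)6, Et2O, 0 °C → rt; Me4NBr, H2O
Reagents that add atoms: tetramethylammonium bromide, C[N+](C)(C)C.[Br-]
Why: α-Lithiation of the enol ether and addition of the vinyllithium to a CO ligand (first stage of the Fischer carbene synthesis) give the acylmetalate, which cation exchange delivers as a storable ammonium salt.

Step 17
Reactants: 24 ammonium acylchromate; 15 C8 alcohol
Product: 26 pentacarbonyl{(1-methoxyvinyl)[(5S,6R,7S,8S)-5,6,7-tris(benzyloxy)-4-oxo-2-(2-phenylethyl)-5,6,7,8-tetrahydro-4H-chromen-8-yloxy]carbene}chromium, via acetoxycarbene complex 25 (not isolated)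
Conditions: 24 (1.5 equiv), AcBr, CH2Cl2, −40 °C; then 15, −40 → −10 °C
Reagents that add atoms: none
Why: O-Acylation of the acylmetalate gives the strongly electrophilic acetoxycarbene, and addition–elimination of the C8 hydroxyl at the carbene carbon exchanges acetate for the alkoxide (alcoholysis of an acyloxycarbene complex); the C8–O bond is not broken, so C8 keeps its configuration.

Step 18
Reactants: 26 chromium carbene complex; 19 diyne ketal
Product: 28 2-{2-hydroxy-4-methoxy-5-[(5S,6R,7S,8S)-5,6,7-tris(benzyloxy)-4-oxo-2-(2-phenylethyl)-5,6,7,8-tetrahydro-4H-chromen-8-yloxy]phenyl}-2-(4-phenylbut-1-yn-1-yl)-1,3-dioxolane, via tricarbonylchromium-bound phenol 27 (not isolated)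
Conditions: 19 (2 equiv), THF, 50 °C, Ar; then MeCN, air, rt
Reagents that add atoms: none
Why: Thermal loss of a cis CO ligand lets the terminal alkyne of 19 bind and insert into the Cr=C bond with its CH carbon attached to the former carbene carbon (C6'–C5'); CO insertion then gives an η4-vinylketene (C4a'–C8a'), and electrocyclisation onto the methoxyvinyl CH2 (C8a'–C8') followed by enolisation gives the chromium-bound phenol 27, which air releases as 28. This is the Dötz benzannulation of an alkenyl(alkoxy)carbene complex with a terminal alkyne, a reaction type known for 1-alkoxyalkenyl carbenes and for carbenes that carry chiral secondary alkoxy groups. Ring C closes by disrotatory 6π-electrocyclic closure of the dienylketene, a formal [3+2+1] annulation inside the chromium coordination sphere. No stereocentre is formed, and C5–C8 are remote spectators whose C–O bonds are not involved. The step needs regioselectivity, which the steric preference of terminal alkynes secures by placing the bulky ketal carbon next to the CO-derived carbon, and chemoselectivity for the terminal alkyne, which is expected because the internal alkyne of 19 is flanked by the quaternary ketal carbon. It also needs a non-oxidising release from chromium, so that the hydroquinone monoether is not taken on to a quinone.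

Step 19
Reactants: 28 phenol ketal
Product: 30 (5S,6R,7S,8S)-5,6,7-tris(benzyloxy)-8-{[7-methoxy-4-oxo-2-(2-phenylethyl)-4H-chromen-6-yl]oxy}-2-(2-phenylethyl)-5,6,7,8-tetrahydro-4H-chromen-4-one, via o-hydroxyaryl ynone 29 (not isolated)
Conditions: TsOH·H2O (cat.), acetone/H2O, 40 °C; then Et2NH, EtOH, rt
Reagents that add atoms: water, O
Why: Acid hydrolysis of the dioxolane (oxocarbenium ion stabilised by the electron-rich aryl ring) frees the ynone, and diethylamine adds to its β-carbon and is displaced by the phenol in a 6-endo addition–elimination that closes ring D without strong base (amine-mediated ynone-to-chromone cyclisation).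

Step 20
Reactants: 30 tri-O-benzyl ether
Product: 31 (5S,6R,7S,8S)-5,6,7-trihydroxy-8-{[7-methoxy-4-oxo-2-(2-phenylethyl)-4H-chromen-6-yl]oxy}-2-(2-phenylethyl)-5,6,7,8-tetrahydro-4H-chromen-4-one (CNP0125425.2)
Conditions: BCl3, C6HMe5, CH2Cl2, −78 °C; then MeOH
Reagents that add atoms: none
Why: Lewis-acid debenzylation with Friedel–Crafts capture of the benzyl cations by pentamethylbenzene cleaves the three benzyl ethers at −78 °C without hydrogenolysis of the C5–O and C8–O bonds, the aryl methyl ether or the pyranone double bonds; no stereocentre is touched.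

**Compound list**

1 | (1S,2S)-3-bromocyclohexa-3,5-diene-1,2-diol | O[C@@H]1C(Br)=CC=C[C@@H]1O | starting material
2 | (3aS,7aS)-4-bromo-2-(4-methoxyphenyl)-3a,7a-dihydro-1,3-benzodioxole | COc1ccc(cc1)C1O[C@@H]2C(Br)=CC=C[C@@H]2O1 | intermediate
3 | (1S,2S)-3-bromo-2-[(4-methoxybenzyl)oxy]cyclohexa-3,5-dien-1-ol | COc1ccc(CO[C@@H]2C(Br)=CC=C[C@@H]2O)cc1 | intermediate
4 | (5S,6S)-5-(benzyloxy)-1-bromo-6-[(4-methoxybenzyl)oxy]cyclohexa-1,3-diene | COc1ccc(CO[C@@H]2C(Br)=CC=C[C@@H]2OCc2ccccc2)cc1 | intermediate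
5 | (1R,4S,5S,6R)-5-(benzyloxy)-3-bromo-4-[(4-methoxybenzyl)oxy]-7-oxabicyclo[4.1.0]hept-2-ene | COc1ccc(CO[C@@H]2C(Br)=C[C@@H]3[C@@H](O3)[C@@H]2OCc2ccccc2)cc1 | intermediate
6 | (1R,2S,5S,6S)-6-(benzyloxy)-4-bromo-5-[(4-methoxybenzyl)oxy]cyclohex-3-ene-1,2-diol | COc1ccc(CO[C@@H]2C(Br)=C[C@H](O)[C@@H](O)[C@@H]2OCc2ccccc2)cc1 | intermediate
7 | (3S,4R,5S,6S)-3,4,5-tris(benzyloxy)-1-bromo-6-[(4-methoxybenzyl)oxy]cyclohex-1-ene | COc1ccc(CO[C@@H]2C(Br)=C[C@H](OCc3ccccc3)[C@@H](OCc3ccccc3)[C@@H]2OCc2ccccc2)cc1 | intermediate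
8 | alkenyl pinacol boronate of 7 (Bpin in place of Br, stereocentres unchanged) | COc1ccc(CO[C@@H]2C(B3OC(C)(C)C(C)(C)O3)=C[C@H](OCc4ccccc4)[C@@H](OCc4ccccc4)[C@@H]2OCc2ccccc2)cc1 | intermediate
9 | (2S,3S,4R,5S)-3,4,5-tris(benzyloxy)-2-[(4-methoxybenzyl)oxy]cyclohexan-1-one | COc1ccc(CO[C@@H]2C(=O)C[C@H](OCc3ccccc3)[C@@H](OCc3ccccc3)[C@@H]2OCc2ccccc2)cc1 | intermediate
10 | 4-phenyl-1-butyne | C#CCCc1ccccc1 | starting material
11 | 5-phenylpent-2-ynal | O=CC#CCCc1ccccc1 | intermediate
12 | (2S,3S,4R,5S)-3,4,5-tris(benzyloxy)-6-(1-hydroxy-5-phenylpent-2-yn-1-yl)-2-[(4-methoxybenzyl)oxy]cyclohexan-1-one | COc1ccc(CO[C@@H]2C(=O)C(C(O)C#CCCc3ccccc3)[C@H](OCc3ccccc3)[C@@H](OCc3ccccc3)[C@@H]2OCc2ccccc2)cc1 | intermediate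
13 | (2S,3S,4R,5S)-3,4,5-tris(benzyloxy)-2-[(4-methoxybenzyl)oxy]-6-(5-phenylpent-2-ynoyl)cyclohexan-1-one | COc1ccc(CO[C@@H]2C(=O)C(C(=O)C#CCCc3ccccc3)[C@H](OCc3ccccc3)[C@@H](OCc3ccccc3)[C@@H]2OCc2ccccc2)cc1 | intermediate
14 | (5S,6R,7S,8S)-5,6,7-tris(benzyloxy)-8-[(4-methoxybenzyl)oxy]-2-(2-phenylethyl)-5,6,7,8-tetrahydro-4H-chromen-4-one | COc1ccc(CO[C@@H]2c3oc(CCc4ccccc4)cc(=O)c3[C@H](OCc3ccccc3)[C@@H](OCc3ccccc3)[C@@H]2OCc2ccccc2)cc1 | intermediate
15 | (5S,6R,7R,8S)-5,6,7-tris(benzyloxy)-8-hydroxy-2-(2-phenylethyl)-5,6,7,8-tetrahydro-4H-chromen-4-one | O[C@@H]1c2oc(CCc3ccccc3)cc(=O)c2[C@H](OCc2ccccc2)[C@@H](OCc2ccccc2)[C@@H]1OCc1ccccc1 | intermediate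
16 | ethynylmagnesium bromide | C#C[Mg]Br | starting material
17 | 7-phenylhepta-1,4-diyn-3-ol (racemic) | C#CC(O)C#CCCc1ccccc1 | intermediate
18 | 7-phenylhepta-1,4-diyn-3-one | C#CC(=O)C#CCCc1ccccc1 | intermediate
19 | 2-ethynyl-2-(4-phenylbut-1-yn-1-yl)-1,3-dioxolane | C#CC1(C#CCCc2ccccc2)OCCO1 | intermediate
20 | methyl vinyl ether | COC=C | starting material
21 | hexacarbonylchromium, Cr(CO)6 | O=C=[Cr](=C=O)(=C=O)(=C=O)(=C=O)=C=O | starting material
22 | 1-methoxyvinyllithium | [Li]C(=C)OC | intermediate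
23 | lithium pentacarbonyl(2-methoxy-1-oxidoprop-2-en-1-ylidene)chromate | [Li+].[O-]C(C(=C)OC)=[Cr](=C=O)(=C=O)(=C=O)(=C=O)=C=O | intermediate
24 | tetramethylammonium pentacarbonyl(2-methoxy-1-oxidoprop-2-en-1-ylidene)chromate | C[N+](C)(C)C.[O-]C(C(=C)OC)=[Cr](=C=O)(=C=O)(=C=O)(=C=O)=C=O | intermediate
25 | pentacarbonyl[acetoxy(1-methoxyvinyl)carbene]chromium | C=C(OC)C(OC(C)=O)=[Cr](=C=O)(=C=O)(=C=O)(=C=O)=C=O | intermediate
26 | pentacarbonyl{(1-methoxyvinyl)[(5S,6R,7S,8S)-5,6,7-tris(benzyloxy)-4-oxo-2-(2-phenylethyl)-5,6,7,8-tetrahydro-4H-chromen-8-yloxy]carbene}chromium | C=C(OC)C(=[Cr](=C=O)(=C=O)(=C=O)(=C=O)=C=O)O[C@@H]1c2oc(CCc3ccccc3)cc(=O)c2[C@H](OCc2ccccc2)[C@@H](OCc2ccccc2)[C@@H]1OCc1ccccc1 | intermediate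
27 | tricarbonyl(η6-arene)chromium complex of phenol 28 (chromium on ring C) | COc1cc(O)c(cc1O[C@@H]1c2oc(CCc3ccccc3)cc(=O)c2[C@H](OCc2ccccc2)[C@@H](OCc2ccccc2)[C@@H]1OCc1ccccc1)C1(C#CCCc2ccccc2)OCCO1.[Cr](=C=O)(=C=O)=C=O | intermediate
28 | 2-{2-hydroxy-4-methoxy-5-[(5S,6R,7S,8S)-5,6,7-tris(benzyloxy)-4-oxo-2-(2-phenylethyl)-5,6,7,8-tetrahydro-4H-chromen-8-yloxy]phenyl}-2-(4-phenylbut-1-yn-1-yl)-1,3-dioxolane | COc1cc(O)c(cc1O[C@@H]1c2oc(CCc3ccccc3)cc(=O)c2[C@H](OCc2ccccc2)[C@@H](OCc2ccccc2)[C@@H]1OCc1ccccc1)C1(C#CCCc2ccccc2)OCCO1 | intermediate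
29 | 1-{2-hydroxy-4-methoxy-5-[(5S,6R,7S,8S)-5,6,7-tris(benzyloxy)-4-oxo-2-(2-phenylethyl)-5,6,7,8-tetrahydro-4H-chromen-8-yloxy]phenyl}-5-phenylpent-2-yn-1-one | COc1cc(O)c(cc1O[C@@H]1c2oc(CCc3ccccc3)cc(=O)c2[C@H](OCc2ccccc2)[C@@H](OCc2ccccc2)[C@@H]1OCc1ccccc1)C(=O)C#CCCc1ccccc1 | intermediate
30 | (5S,6R,7S,8S)-5,6,7-tris(benzyloxy)-8-{[7-methoxy-4-oxo-2-(2-phenylethyl)-4H-chromen-6-yl]oxy}-2-(2-phenylethyl)-5,6,7,8-tetrahydro-4H-chromen-4-one | COc1cc2oc(CCc3ccccc3)cc(=O)c2cc1O[C@@H]1c2oc(CCc3ccccc3)cc(=O)c2[C@H](OCc2ccccc2)[C@@H](OCc2ccccc2)[C@@H]1OCc1ccccc1 | intermediate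
31 | (5S,6R,7S,8S)-5,6,7-trihydroxy-8-{[7-methoxy-4-oxo-2-(2-phenylethyl)-4H-chromen-6-yl]oxy}-2-(2-phenylethyl)-5,6,7,8-tetrahydro-4H-chromen-4-one | COc1cc2oc(CCc3ccccc3)cc(=O)c2cc1O[C@@H]1c2oc(CCc3ccccc3)cc(=O)c2[C@H](O)[C@@H](O)[C@@H]1O | target

**Step count and risks**

Total step count: 20. Longest linear sequence: 15 steps (steps 1–7, 9–12, 17–20).

Steps most likely to fail:

First, step 18 (benzannulation). The internal alkyne of 19 may compete for the unsaturated chromium centre, or a second alkyne molecule may be taken up before CO insertion, so that the vinylketene is diverted from ring closure. The fallback sets out from 26 and returns at 30. The benzannulation would be run with the mono-alkyne 2-ethynyl-2-methyl-1,3-dioxolane F1 (from 3-butyn-2-one by the ketalisation of step 15), which should give the aryl methyl ketone ketal F2. Aqueous acid (TsOH, acetone/H2O) would free the o-hydroxyacetophenone F3. Pyrrolidine-mediated Kabbe condensation of F3 with 3-phenylpropanal (enamine aldol condensation and oxa-Michael closure, no strong base) would give the 2-(2-phenylethyl)chroman-4-one F4. Aerobic dehydrogenation with Pd(OCOCF3)2/DMSO (O2, AcOH, 80 °C) would then introduce the C2'=C3' double bond and give 30.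

Second, step 17 (carbene formation). The hindered C8 hydroxyl next to the electron-poor pyranone may add too slowly, so that the acetoxycarbene 25 decomposes before the exchange. The fallback sets out from 15 and returns at 30; it makes the C8–O–C6' bond by Mitsunobu etherification instead. Because that reaction inverts C8, the alcohol is inverted first: Mitsunobu esterification of 15 with 4-nitrobenzoic acid (PPh3, DIAD) would give the (8R)-4-nitrobenzoate F5, and brief methanolysis (K2CO3, MeOH, 0 °C) the (8R)-alcohol F6. The phenol partner is made from 1-(2,5-dihydroxy-4-methoxyphenyl)ethanone: Claisen condensation with ethyl 3-phenylpropanoate (NaH, THF; harmless here because no tetrahydrochromone is present) would give 1-(2,5-dihydroxy-4-methoxyphenyl)-5-phenylpentane-1,3-dione F7, and cyclodehydration (HCl, MeOH) 6-hydroxy-7-methoxy-2-(2-phenylethyl)chromone F8. Mitsunobu coupling of F6 with F8 (PPh3, DIAD, toluene) would restore the 8S configuration and give 30.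

Third, step 9 (aldol addition). Enolisation may go towards the methine bearing OPMB, or the lithium enolate may lose benzyl alkoxide by β-elimination before the aldehyde arrives. The fallback sets out from 7 and returns at 12, so it also bypasses ketone 9. Bromine–lithium exchange on 7 (t-BuLi, Et2O, −78 °C) and oxidation of the alkenyllithium with Me3SiOOSiMe3 would give the regiodefined trimethylsilyl enol ether F9. Mukaiyama aldol addition of F9 to ynal 11 (BF3·OEt2, CH2Cl2, −78 °C) would give 12.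

**Further compounds**

F1 | step 18 | 2-ethynyl-2-methyl-1,3-dioxolane | CC1(C#C)OCCO1
F2 | step 18 | 2-{2-hydroxy-4-methoxy-5-[(5S,6R,7S,8S)-5,6,7-tris(benzyloxy)-4-oxo-2-(2-phenylethyl)-5,6,7,8-tetrahydro-4H-chromen-8-yloxy]phenyl}-2-methyl-1,3-dioxolane | CC1(OCCO1)c1cc(O[C@@H]2c3oc(CCc4ccccc4)cc(=O)c3[C@H](OCc3ccccc3)[C@@H](OCc3ccccc3)[C@@H]2OCc2ccccc2)c(OC)cc1O
F3 | step 18 | 1-{2-hydroxy-4-methoxy-5-[(5S,6R,7S,8S)-5,6,7-tris(benzyloxy)-4-oxo-2-(2-phenylethyl)-5,6,7,8-tetrahydro-4H-chromen-8-yloxy]phenyl}ethanone | CC(=O)c1cc(O[C@@H]2c3oc(CCc4ccccc4)cc(=O)c3[C@H](OCc3ccccc3)[C@@H](OCc3ccccc3)[C@@H]2OCc2ccccc2)c(OC)cc1O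
F4 | step 18 | (5S,6R,7S,8S)-5,6,7-tris(benzyloxy)-8-{[7-methoxy-4-oxo-2-(2-phenylethyl)chroman-6-yl]oxy}-2-(2-phenylethyl)-5,6,7,8-tetrahydro-4H-chromen-4-one (both configurations at C2') | COc1cc2OC(CCc3ccccc3)CC(=O)c2cc1O[C@@H]1c2oc(CCc3ccccc3)cc(=O)c2[C@H](OCc2ccccc2)[C@@H](OCc2ccccc2)[C@@H]1OCc1ccccc1
F5 | step 17 | (5S,6R,7S,8R)-5,6,7-tris(benzyloxy)-4-oxo-2-(2-phenylethyl)-5,6,7,8-tetrahydro-4H-chromen-8-yl 4-nitrobenzoate | O=C(O[C@H]1c2oc(CCc3ccccc3)cc(=O)c2[C@H](OCc2ccccc2)[C@@H](OCc2ccccc2)[C@@H]1OCc1ccccc1)c1ccc(cc1)[N+](=O)[O-]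
F6 | step 17 | (5S,6R,7R,8R)-5,6,7-tris(benzyloxy)-8-hydroxy-2-(2-phenylethyl)-5,6,7,8-tetrahydro-4H-chromen-4-one | O[C@H]1c2oc(CCc3ccccc3)cc(=O)c2[C@H](OCc2ccccc2)[C@@H](OCc2ccccc2)[C@@H]1OCc1ccccc1
F7 | step 17 | 1-(2,5-dihydroxy-4-methoxyphenyl)-5-phenylpentane-1,3-dione | COc1cc(O)c(cc1O)C(=O)CC(=O)CCc1ccccc1
F8 | step 17 | 6-hydroxy-7-methoxy-2-(2-phenylethyl)-4H-chromen-4-one | COc1cc2oc(CCc3ccccc3)cc(=O)c2cc1O
F9 | step 9 | {[(3S,4R,5S,6S)-3,4,5-tris(benzyloxy)-6-[(4-methoxybenzyl)oxy]cyclohex-1-en-1-yl]oxy}trimethylsilane | COc1ccc(CO[C@@H]2C(O[Si](C)(C)C)=C[C@H](OCc3ccccc3)[C@@H](OCc3ccccc3)[C@@H]2OCc2ccccc2)cc1
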